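**Plan**

- Retrosynthesis: cut the C10 ester C–O (tetradecanoyl chloride); take the ring carbinol C7 back through its ketone to a C7–SiMe2Ph group; then open the oxolane at O1–C6 and C8–C9 into (R)-3-silyloct-1-ene and an (R)-2-alkoxyundec-10-enal.
- Enabling feature: the oxolane carries oxygen on C7, next to the pentyl-bearing O–CH (C6), has a CH2 at C8, and has an oxygenated carbon (C10) beside the other O–CH (C9). This is the pattern left by an allylsilane/aldehyde [3+2] annulation with 1,2-silyl shift on a chelated α-alkoxy aldehyde.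
- Forward: the silane (steps 1–2) and the aldehyde (steps 3–6) are made separately; step 7 joins them and closes the only ring; steps 8–12 turn Si into OH, exchange the naphthylmethyl ether for the myristate while C7 is a ketone, and end with the ketone reduction.
- Stereochemistry: C10 from (R)-trityl glycidyl ether; C6 from the catalyst-controlled allylic silylation, inverted in the ring closure; C9 from chelation control; C7 from hydride attack anti to the pentyl group.

Key step: step 7

Remark: atoms are numbered along the nonadecene chain (O1 ring oxygen, C6 ring carbon with pentyl, C7 ring CHOH, C8 ring CH2, C9 ring carbon with the side chain, C10 ester carbinol). The tin chelate of the α-(2-naphthylmethoxy) aldehyde is assumed to behave like that of an α-benzyloxy aldehyde.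

**Route**

Step 1
Reactants: 1 (E)-oct-2-en-1-ol
Product: 2 (E)-oct-2-en-1-yl diethyl phosphate
Conditions: ClP(O)(OEt)2, pyridine, DMAP (cat.), CH2Cl2, 0 °C to rt
Reagents that add atoms: diethyl chlorophosphate, CCOP(=O)(Cl)OCC
Why: O-phosphorylation of the primary allylic alcohol under base should give the unrearranged allylic phosphate, the leaving group needed for the copper-catalysed SN2′ substitution.

Step 2
Reactants: 2 (E)-oct-2-en-1-yl diethyl phosphate
Product: 3 (R)-dimethyl(oct-1-en-3-yl)(phenyl)silane
Conditions: PhMe2Si–Bpin, CuCl (5 mol %), chiral imidazolinium salt (NHC precursor, 6 mol %, enantiomer selected for the (R)-silane), NaOMe, THF, 0 °C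
Reagents that add atoms: 2-[dimethyl(phenyl)silyl]-4,4,5,5-tetramethyl-1,3,2-dioxaborolane, CC1(C)OB(OC1(C)C)[Si](C)(C)c1ccccc1
Why: Copper-catalysed enantioselective γ-selective allylic silylation (SN2′ substitution with a silylboronate): methoxide cleaves the Si–B bond and the chiral NHC–copper silyl species adds to one alkene face and expels phosphate, so the ligand sets the silicon-bearing stereocenter.

Step 3
Reactants: 4 8-bromooct-1-ene; 5 (R)-trityl glycidyl ether
Product: 7 (2R)-1-(triphenylmethoxy)undec-10-en-2-ol, via oct-7-enylmagnesium bromide 6 (not isolated)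
Conditions: Mg, THF, rt (gives 6); then 5, CuI (10 mol %), THF, −30 to 0 °C; aq. NH4Cl
Reagents that add atoms: magnesium, [Mg] (retained in 6 only)
Why: Copper-catalysed Grignard opening of a terminal epoxide occurs at the unsubstituted carbon, so the purchased stereocenter is untouched and becomes C10 (R).

Step 4
Reactants: 7 (2R)-1-(triphenylmethoxy)undec-10-en-2-ol
Product: 8 2-({[(2R)-1-(triphenylmethoxy)undec-10-en-2-yl]oxy}methyl)naphthalene
Conditions: NaH, 2-(bromomethyl)naphthalene, n-Bu4NI (cat.), THF/DMF, 0 °C to rt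
Reagents that add atoms: 2-(bromomethyl)naphthalene, BrCc1ccc2ccccc2c1
Why: Williamson etherification installs a 2-naphthylmethyl (NAP) ether, a benzyl-type ether that can chelate tin in step 7 and is later removed oxidatively without touching the terminal alkene.

Step 5
Reactants: 8 2-({[(2R)-1-(triphenylmethoxy)undec-10-en-2-yl]oxy}methyl)naphthalene
Product: 9 (2R)-2-(naphthalen-2-ylmethoxy)undec-10-en-1-ol
Conditions: TsOH·H2O (cat.), MeOH/CH2Cl2, rt
Reagents that add atoms: none
Why: Acid-catalysed solvolysis of the trityl ether (SN1 detritylation) should free the primary alcohol while the NAP ether and the alkene are inert.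

Step 6
Reactants: 9 (2R)-2-(naphthalen-2-ylmethoxy)undec-10-en-1-ol
Product: 10 (2R)-2-(naphthalen-2-ylmethoxy)undec-10-enal
Conditions: Dess–Martin periodinane, CH2Cl2, 0 °C to rt; used at once in step 7
Reagents that add atoms: none
Why: Dess–Martin oxidation under near-neutral conditions should give the α-alkoxy aldehyde without epimerising the α-stereocenter.

Step 7
Reactants: 10 (2R)-2-(naphthalen-2-ylmethoxy)undec-10-enal; 3 (R)-dimethyl(oct-1-en-3-yl)(phenyl)silane
Product: 12 [(2S,3R,5R)-5-[(1R)-1-(naphthalen-2-ylmethoxy)dec-9-en-1-yl]-2-pentyloxolan-3-yl]dimethyl(phenyl)silane, via β-silyl cation 11 (not isolated)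
Conditions: SnCl4 (1.05 equiv), 4 Å MS, CH2Cl2, −78 °C; then 3 (1.3 equiv), −78 to −45 °C; Et3N, aq. NaHCO3
Reagents that add atoms: none
Why: SnCl4 binds the carbonyl and NAP-ether oxygens of 10 in a five-membered chelate; the CH2 terminus of 3 adds to the carbonyl carbon on the chelate face opposite the C11 chain and anti to the C–Si bond (anti-SE′) to give the silicon-bridged β-silyl cation 11, and the tin alkoxide oxygen then attacks C6 from the side opposite silicon, so that silicon ends on C7 (1,2-shift) and the O1–C6 bond closes the ring. The closest known reaction type is the [3+2] annulation of α-chiral allyl(dimethylphenyl)silanes with tin-chelated α-alkoxy aldehydes, which gives 2,5-trans-3-silyloxolanes. The oxolane, the only ring of the target, closes by a 5-endo opening of the three-membered siliranium ring (equivalently, capture of the C6 cation after the silyl shift). C9 (R) is set by chelation control, C6 (S) comes from the silane stereocenter with inversion, C7 (R, silyl trans to pentyl) follows from the suprafacial silyl shift in the conformer with the C6 hydrogen eclipsing the alkene, and the 2,5-trans relation results because the (R)-silane and the open face of the (R)-aldehyde chelate meet in the antiperiplanar arrangement that keeps the silicon-bearing carbon on the aldehyde-hydrogen side, away from the tin ligands. The step needs ring closure to outrun chloride-induced loss of silicon (Hosomi–Sakurai pathway) and reaction at the allylsilane instead of the remote monosubstituted alkene; the internally held chelated alkoxide, the α-branched dimethylphenylsilyl group and −78 °C favour closure, and the allylsilane is by far the more nucleophilic alkene.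

Step 8
Reactants: 12 [(2S,3R,5R)-5-[(1R)-1-(naphthalen-2-ylmethoxy)dec-9-en-1-yl]-2-pentyloxolan-3-yl]dimethyl(phenyl)silane
Product: 13 (2S,3R,5R)-5-[(1R)-1-(naphthalen-2-ylmethoxy)dec-9-en-1-yl]-2-pentyloxolan-3-ol
Conditions: KH, t-BuOOH, n-Bu4NF, NMP, 0 to 50 °C
Reagents that add atoms: tert-butyl hydroperoxide, CC(C)(C)OO
Why: Tamao–Fleming oxidation in its basic variant (nucleophilic cleavage of the Si–phenyl bond, then 1,2-migration of carbon from silicon to peroxide oxygen) should replace C–Si by C–OH with retention, and the absence of electrophiles spares the terminal alkene.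

Step 9
Reactants: 13 (2S,3R,5R)-5-[(1R)-1-(naphthalen-2-ylmethoxy)dec-9-en-1-yl]-2-pentyloxolan-3-ol
Product: 14 (2S,5R)-5-[(1R)-1-(naphthalen-2-ylmethoxy)dec-9-en-1-yl]-2-pentyloxolan-3-one
Conditions: Dess–Martin periodinane, CH2Cl2, 0 °C to rt
Reagents that add atoms: none
Why: Dess–Martin oxidation turns the ring carbinol of the wrong configuration (trans to pentyl) into the oxolan-3-one so that C7 can be reset by hydride delivery, and the non-basic conditions should leave the adjacent C6 stereocenter alone.

Step 10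
Reactants: 14 (2S,5R)-5-[(1R)-1-(naphthalen-2-ylmethoxy)dec-9-en-1-yl]-2-pentyloxolan-3-one
Product: 15 (2S,5R)-5-[(1R)-1-hydroxydec-9-en-1-yl]-2-pentyloxolan-3-one
Conditions: DDQ, CH2Cl2/pH 7 phosphate buffer (10:1), 0 °C to rt
Reagents that add atoms: none
Why: Oxidative cleavage of the NAP ether by DDQ (hydride abstraction at the naphthylmethyl position, hydrolysis of the oxocarbenium ion) should free the side-chain hydroxyl while the ring oxygen function is held as a ketone and the alkene is untouched.

Step 11
Reactants: 15 (2S,5R)-5-[(1R)-1-hydroxydec-9-en-1-yl]-2-pentyloxolan-3-one; 16 tetradecanoyl chloride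
Product: 17 (1R)-1-[(2R,5S)-4-oxo-5-pentyloxolan-2-yl]dec-9-en-1-yl tetradecanoate
Conditions: pyridine, DMAP (cat.), CH2Cl2, 0 °C
Reagents that add atoms: none
Why: DMAP-catalysed acylation of the only hydroxyl group places the myristate on O10 unambiguously, because the ring oxygen function is still a ketone.

Step 12
Reactants: 17 (1R)-1-[(2R,5S)-4-oxo-5-pentyloxolan-2-yl]dec-9-en-1-yl tetradecanoate
Product: 18 (1R)-1-[(2R,4S,5S)-4-hydroxy-5-pentyloxolan-2-yl]dec-9-en-1-yl tetradecanoate
Conditions: LiBH(s-Bu)3, THF, −78 °C; aq. NH4Cl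
Reagents that add atoms: none
Why: Diastereoselective ketone reduction with a bulky borohydride (L-Selectride reduction) should deliver hydride to the oxolan-3-one face opposite the adjacent pentyl group, giving the C7 hydroxyl cis to pentyl (S), and the ester is not reduced at this temperature.

**Compound list**

1 | (E)-oct-2-en-1-ol | CCCCC/C=C/CO | starting material
2 | (E)-oct-2-en-1-yl diethyl phosphate | CCCCC/C=C/COP(=O)(OCC)OCC | intermediate
3 | (R)-dimethyl(oct-1-en-3-yl)(phenyl)silane | C=C[C@@H](CCCCC)[Si](C)(C)c1ccccc1 | intermediate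
4 | 8-bromooct-1-ene | C=CCCCCCCBr | starting material
5 | (R)-trityl glycidyl ether, (2R)-2-[(triphenylmethoxy)methyl]oxirane | C(OC(c1ccccc1)(c1ccccc1)c1ccccc1)[C@H]1CO1 | starting material
6 | oct-7-enylmagnesium bromide | C=CCCCCCC[Mg]Br | intermediate (not isolated)
7 | (2R)-1-(triphenylmethoxy)undec-10-en-2-ol | C=CCCCCCCC[C@@H](O)COC(c1ccccc1)(c1ccccc1)c1ccccc1 | intermediate
8 | 2-({[(2R)-1-(triphenylmethoxy)undec-10-en-2-yl]oxy}methyl)naphthalene | C=CCCCCCCC[C@@H](OCc1ccc2ccccc2c1)COC(c1ccccc1)(c1ccccc1)c1ccccc1 | intermediate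
9 | (2R)-2-(naphthalen-2-ylmethoxy)undec-10-en-1-ol | C=CCCCCCCC[C@@H](OCc1ccc2ccccc2c1)CO | intermediate
10 | (2R)-2-(naphthalen-2-ylmethoxy)undec-10-enal | C=CCCCCCCC[C@@H](OCc1ccc2ccccc2c1)C=O | intermediate
11 | β-silyl cation: adduct after C8–C9 bond formation, C9 alkoxide on tin (drawn as free alkoxide, SnCl4 omitted), cation at C7 bridged by silicon, silane stereocenter unchanged | C=CCCCCCCC[C@@H](OCc1ccc2ccccc2c1)[C@H]([O-])C[CH+][C@@H](CCCCC)[Si](C)(C)c1ccccc1 | intermediate (not isolated)
12 | [(2S,3R,5R)-5-[(1R)-1-(naphthalen-2-ylmethoxy)dec-9-en-1-yl]-2-pentyloxolan-3-yl]dimethyl(phenyl)silane | C=CCCCCCCC[C@@H](OCc1ccc2ccccc2c1)[C@H]1C[C@@H]([Si](C)(C)c2ccccc2)[C@H](CCCCC)O1 | intermediate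
13 | (2S,3R,5R)-5-[(1R)-1-(naphthalen-2-ylmethoxy)dec-9-en-1-yl]-2-pentyloxolan-3-ol | C=CCCCCCCC[C@@H](OCc1ccc2ccccc2c1)[C@H]1C[C@@H](O)[C@H](CCCCC)O1 | intermediate
14 | (2S,5R)-5-[(1R)-1-(naphthalen-2-ylmethoxy)dec-9-en-1-yl]-2-pentyloxolan-3-one | C=CCCCCCCC[C@@H](OCc1ccc2ccccc2c1)[C@H]1CC(=O)[C@H](CCCCC)O1 | intermediate
15 | (2S,5R)-5-[(1R)-1-hydroxydec-9-en-1-yl]-2-pentyloxolan-3-one | C=CCCCCCCC[C@@H](O)[C@H]1CC(=O)[C@H](CCCCC)O1 | intermediate
16 | tetradecanoyl chloride | CCCCCCCCCCCCCC(=O)Cl | starting material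
17 | (1R)-1-[(2R,5S)-4-oxo-5-pentyloxolan-2-yl]dec-9-en-1-yl tetradecanoate | C=CCCCCCCC[C@@H](OC(=O)CCCCCCCCCCCCC)[C@H]1CC(=O)[C@H](CCCCC)O1 | intermediate
18 | (1R)-1-[(2R,4S,5S)-4-hydroxy-5-pentyloxolan-2-yl]dec-9-en-1-yl tetradecanoate | C=CCCCCCCC[C@@H](OC(=O)CCCCCCCCCCCCC)[C@H]1C[C@H](O)[C@H](CCCCC)O1 | target

**Count and risks**

Total step count: 12. Longest linear sequence: 10 steps (steps 3 to 12); the silane branch (steps 1 and 2) joins at step 7.

Steps most likely to fail:

1. Step 7. Chloride-induced loss of silicon from the β-silyl cation (open-chain allylation) may outrun ring closure, and the face pairing of chelate and silane may erode. Fallback, setting out from 10 and 3 and coming back at 13: the union is run on purpose as a chelation-controlled Hosomi–Sakurai allylation (TiCl4, CH2Cl2, −78 °C; racemic 3 suffices) to the (E)-homoallylic alcohol (6E,9R,10R)-10-(naphthalen-2-ylmethoxy)nonadeca-6,18-dien-9-ol F1. Shi epoxidation of the trans-disubstituted alkene (D-fructose-derived ketone, KHSO5, K2CO3 buffer, MeCN/dimethoxymethane/H2O, 0 °C), which should react faster than the monosubstituted alkene, is expected to give the (6R,7R)-epoxy alcohol (2R,3R)-3-(naphthalen-2-ylmethoxy)-1-[(2R,3R)-3-pentyloxiran-2-yl]dodec-11-en-2-ol F2. Camphorsulfonic acid in CH2Cl2 should then close the O1–C6 bond by 5-endo epoxide opening with inversion at C6 and give 13.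

2. Step 8. Fluoride- or alkoxide-triggered anti-elimination of the β-silyl ether (ring opening), or incomplete cleavage of the Si–phenyl bond, may replace the oxidation. Fallback, setting out from 12 and coming back at 13: silicon oxidation is given up and the elimination is used. BF3·OEt2 in CH2Cl2 (−78 to 0 °C) should open the β-silyl ether by Peterson-type anti-elimination to the (E)-homoallylic alcohol (6E,9R,10R)-10-(naphthalen-2-ylmethoxy)nonadeca-6,18-dien-9-ol F3 (same structure as F1). Shi epoxidation as above to the epoxy alcohol (2R,3R)-3-(naphthalen-2-ylmethoxy)-1-[(2R,3R)-3-pentyloxiran-2-yl]dodec-11-en-2-ol F4, then acid-mediated 5-endo closure, returns to 13 with the C7 oxygen now coming from the epoxide.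

3. Step 12. Facial selectivity of hydride delivery may be poor (the C9 side chain lies on the attacked face), or C6 may epimerise under base while the ketone is carried through steps 10 and 11. Fallback, setting out from 13 and coming back at 18: C7 is inverted by substitution instead of oxidation and reduction. Mitsunobu reaction of 13 (PPh3, DIAD, ClCH2CO2H, toluene, 0 °C to rt) should give the inverted ester (2S,3S,5R)-5-[(1R)-1-(naphthalen-2-ylmethoxy)dec-9-en-1-yl]-2-pentyloxolan-3-yl 2-chloroacetate F5. DDQ in wet CH2Cl2 frees the side-chain alcohol (2S,3S,5R)-5-[(1R)-1-hydroxydec-9-en-1-yl]-2-pentyloxolan-3-yl 2-chloroacetate F6. Acylation with 16 (pyridine, CH2Cl2, 0 °C) gives the diester (1R)-1-[(2R,4S,5S)-4-(2-chloroacetoxy)-5-pentyloxolan-2-yl]dec-9-en-1-yl tetradecanoate F7. Thiourea, NaHCO3, EtOH, 50 °C should remove only the chloroacetate and give 18.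

**Further compounds**

F1 | step 7 | (6E,9R,10R)-10-(naphthalen-2-ylmethoxy)nonadeca-6,18-dien-9-ol | C=CCCCCCCC[C@@H](OCc1ccc2ccccc2c1)[C@H](O)C/C=C/CCCCC
F2 | step 7 | (2R,3R)-3-(naphthalen-2-ylmethoxy)-1-[(2R,3R)-3-pentyloxiran-2-yl]dodec-11-en-2-ol | C=CCCCCCCC[C@@H](OCc1ccc2ccccc2c1)[C@H](O)C[C@H]1O[C@@H]1CCCCC
F3 | step 8 | (6E,9R,10R)-10-(naphthalen-2-ylmethoxy)nonadeca-6,18-dien-9-ol | C=CCCCCCCC[C@@H](OCc1ccc2ccccc2c1)[C@H](O)C/C=C/CCCCC
F4 | step 8 | (2R,3R)-3-(naphthalen-2-ylmethoxy)-1-[(2R,3R)-3-pentyloxiran-2-yl]dodec-11-en-2-ol | C=CCCCCCCC[C@@H](OCc1ccc2ccccc2c1)[C@H](O)C[C@H]1O[C@@H]1CCCCC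
F5 | step 12 | (2S,3S,5R)-5-[(1R)-1-(naphthalen-2-ylmethoxy)dec-9-en-1-yl]-2-pentyloxolan-3-yl 2-chloroacetate | C=CCCCCCCC[C@@H](OCc1ccc2ccccc2c1)[C@H]1C[C@H](OC(=O)CCl)[C@H](CCCCC)O1
F6 | step 12 | (2S,3S,5R)-5-[(1R)-1-hydroxydec-9-en-1-yl]-2-pentyloxolan-3-yl 2-chloroacetate | C=CCCCCCCC[C@@H](O)[C@H]1C[C@H](OC(=O)CCl)[C@H](CCCCC)O1
F7 | step 12 | (1R)-1-[(2R,4S,5S)-4-(2-chloroacetoxy)-5-pentyloxolan-2-yl]dec-9-en-1-yl tetradecanoate | C=CCCCCCCC[C@@H](OC(=O)CCCCCCCCCCCCC)[C@H]1C[C@H](OC(=O)CCl)[C@H](CCCCC)O1
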